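**Plan**

- Retrosynthesis: the seven O–benzyl bonds are cut first, then the interflavan bond C4(upper unit)–C8(lower unit). In the lower unit the aryl C–O bonds at C5 and C7 go back to C–F, the C3–O bond goes back to a C2=C3 enol ether, and C3–C4 and O1–C8a are then cut together. In the upper unit C4–OH goes back to the ketone and C2–aryl to a chromone.
- Forward: ring C of the lower unit is closed first, in one operation, from an aryl methyl ketone (ring B, C2, C3) and 2,4,6-trifluorobenzyl bromide (C4 and ring A). Hydroboration and fluorine-to-benzyloxy exchange follow. The upper flavan comes from conjugate addition to a chromone and reduction. The two units are joined in the last step but one, and all benzyl groups are removed last.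
- Enabling feature: in the lower flavan-3-ol, O1 and C3 are both bonded to C2, and the benzylic C4 sits on C4a next to C8a of ring A. With C2 at the ketone level, O1–C2–C3 is one enolate (oxygen and carbon nucleophile). Ring A written as a 2,4,6-trifluorophenyl group makes C4/C8a a benzylic-halide/SNAr double electrophile, and the two remaining fluorines are the later 5- and 7-oxygens.
- Stereochemistry: lower C2 and C3 (2R,3S, trans) are set together by one reagent-controlled syn-hydroboration of the C2=C3 enol ether. Upper C2 (S) comes from a ligand-controlled conjugate addition. Upper C4 (R, trans to the 2-aryl group) comes from axial attack of the lower unit on the flavan-4-yl cation.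

Key step: step 1

Remark 1: compounds 1, 2, 10 and 12 are taken as catalogue compounds; enolates are treated as the ionised forms of their ketones and carry no numbers of their own.
Remark 2: in steps 2 and 5 the antipode of the chiral reagent or ligand is the one expected by analogy with the closest substrate classes (1-arylcycloalkenes; cyclic enones); if the sense proved reversed, the other antipode would be taken.

**Step 1**
Reactants: 1 1-[3,4-bis(benzyloxy)phenyl]ethan-1-one; 2 2-(bromomethyl)-1,3,5-trifluorobenzene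
Product: 4 2-[3,4-bis(benzyloxy)phenyl]-5,7-difluoro-4H-chromene, via trifluorophenyl propanone 3 (not isolated)
Conditions: KN(SiMe3)2 (1.05 equiv), THF, −78 °C; 2 (0.95 equiv), −78 → 0 °C; then KN(SiMe3)2 (0.95 equiv), DMPU, 0 → 45 °C
Reagents that add atoms: none
Why: The potassium enolate of 1 is benzylated at carbon by 2 (SN2, forms C3–C4) to give ketone 3, and the (Z)-potassium enolate of 3, made by the second portion of base, attacks an ortho C–F carbon through oxygen in an addition–elimination (SNAr) that forms O1–C8a and expels fluoride. The closest known reaction types are the domino C-benzylation/intramolecular O-arylation of enolisable carbonyl compounds with 2-halobenzyl halides to give 4H-chromenes and the SNAr ring closure of oxygen nucleophiles onto polyfluoroarenes. The pyran ring (ring C) closes as a 6-(enolendo)-exo-trig addition–elimination, and closure through carbon is excluded because it would need a four-membered ring. No stereocentre is formed, since C2 and C3 emerge as the enol ether double bond and are set together in step 2. The step needs C- over O-benzylation and mono- over dialkylation (soft benzylic bromide, low temperature, slight excess of 1, base in two portions) and a single site of ring closure, which the symmetric ring secures because both ortho fluorines are equivalent while the two remaining fluorines, meta to the reacting carbon, activate it.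

**Step 2**
Reactants: 4 2-[3,4-bis(benzyloxy)phenyl]-5,7-difluoro-4H-chromene
Product: 6 (2R,3S)-2-[3,4-bis(benzyloxy)phenyl]-5,7-difluoro-3,4-dihydro-2H-chromen-3-ol, via flavanyl isopinocampheyl borane 5 (not isolated)
Conditions: dIpcBH2 (isopinocampheylborane from (+)-α-pinene, titrated THF solution, 1.5 equiv), THF, −25 °C; then NaOH (3 M aq), H2O2 (30 % aq), 0 → 25 °C
Reagents that add atoms: hydrogen peroxide, OO; isopinocampheylborane, C[C@H]1[C@H](B)C[C@@H]2C[C@H]1C2(C)C (its boron and terpene group remain only in 5)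
Why: Asymmetric hydroboration–oxidation of the enol ether should put boron on C3 (β to the ring oxygen, the carbon without the aryl group) and hydrogen on C2 from the same face, so that the C3 oxygen and the C2 aryl group end trans, with the face chosen by the isopinocampheyl group (by analogy with 1-phenylcyclopentene, which gives the (1S,2R)-trans alcohol with this reagent, O1 taking the place of the ring CH2) and with retention in the C–B oxidation.

**Step 3**
Reactants: 6 (2R,3S)-2-[3,4-bis(benzyloxy)phenyl]-5,7-difluoro-3,4-dihydro-2H-chromen-3-ol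
Product: 9 (2R,3S)-5,7-bis(benzyloxy)-2-[3,4-bis(benzyloxy)phenyl]-3,4-dihydro-2H-chromen-3-ol, via 7-benzyloxy-5-fluoro flavanol 7 (not isolated), via 5-benzyloxy-7-fluoro flavanol 8 (not isolated)
Conditions: NaOCH2Ph (1 M in PhCH2OH, 6 equiv), DMI, 90 → 140 °C, argon
Reagents that add atoms: sodium benzyloxide, [Na+].[O-]Cc1ccccc1
Why: Two successive SNAr displacements of fluoride by benzyloxide should be possible because each fluorine is meta to O1 and meta to the other fluorine (or to the first benzyloxy group once it is in place), so no ortho or para donor opposes the anionic adduct, while the C3 alkoxide is a spectator (closure onto C5 would need a bridged ring) and neither stereocentre is acidic.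

**Step 4**
Reactants: 10 7-hydroxy-4H-chromen-4-one
Product: 11 7-(benzyloxy)-4H-chromen-4-one
Conditions: PhCH2Br (1.2 equiv), K2CO3 (1.5 equiv), DMF, 25 °C
Reagents that add atoms: benzyl bromide, BrCc1ccccc1
Why: Williamson ether synthesis on the acidic vinylogous-acid phenol should proceed cleanly at oxygen.

**Step 5**
Reactants: 11 7-(benzyloxy)-4H-chromen-4-one; 12 [3,4-bis(benzyloxy)phenyl]boronic acid
Product: 13 (2S)-7-(benzyloxy)-2-[3,4-bis(benzyloxy)phenyl]-2,3-dihydro-4H-chromen-4-one
Conditions: Pd(OCOCF3)2 (5 mol %), (R)-t-BuPyOx (6 mol %), NH4PF6 (30 mol %), H2O (5 equiv), 12 (2 equiv), ClCH2CH2Cl, 60 °C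
Reagents that add atoms: none
Why: Palladium-catalysed asymmetric conjugate addition of an arylboronic acid to a chromone (Hayashi–Miyaura type) should set the 2S centre by ligand-controlled delivery of the aryl group to the Re face of C2, under near-neutral conditions that avoid the base-induced ring opening that racemises flavanones.

**Step 6**
Reactants: 13 (2S)-7-(benzyloxy)-2-[3,4-bis(benzyloxy)phenyl]-2,3-dihydro-4H-chromen-4-one
Product: 14 (2S,4S)-7-(benzyloxy)-2-[3,4-bis(benzyloxy)phenyl]-3,4-dihydro-2H-chromen-4-ol (2,4-cis)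
Conditions: NaBH4 (1.5 equiv), THF/MeOH (1:1), 0 °C
Reagents that add atoms: none
Why: Borohydride reduction of the ketone should give mainly the 2,4-cis alcohol by axial hydride delivery, and since C4 is ionised in step 7 either epimer serves.

**Step 7**
Reactants: 9 (2R,3S)-5,7-bis(benzyloxy)-2-[3,4-bis(benzyloxy)phenyl]-3,4-dihydro-2H-chromen-3-ol (3 equiv); 14 (2S,4S)-7-(benzyloxy)-2-[3,4-bis(benzyloxy)phenyl]-3,4-dihydro-2H-chromen-4-ol
Product: 15 (2R,3S)-5,7-bis(benzyloxy)-2-[3,4-bis(benzyloxy)phenyl]-8-{(2S,4R)-7-(benzyloxy)-2-[3,4-bis(benzyloxy)phenyl]-3,4-dihydro-2H-chromen-4-yl}-3,4-dihydro-2H-chromen-3-ol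
Conditions: Me3SiOTf (0.2 equiv), 4 Å molecular sieves, CH2Cl2, −78 → −40 °C; Et3N quench; excess 9 recovered
Reagents that add atoms: none
Why: In this dehydrative Friedel–Crafts alkylation (the flavan-4-ol/flavan-3-ol condensation used for proanthocyanidins) ionisation of 14 with loss of water should give a benzylic cation stabilised by the para 7-benzyloxy group and by O1, which C8 of 9 (the less hindered nucleophilic position of ring A, excess 9 suppressing a second alkylation) attacks along the axial trajectory of the half-chair with the 2-aryl group equatorial, placing the new aryl group trans to it (4R).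

**Step 8**
Reactants: 15 (2R,3S)-5,7-bis(benzyloxy)-2-[3,4-bis(benzyloxy)phenyl]-8-{(2S,4R)-7-(benzyloxy)-2-[3,4-bis(benzyloxy)phenyl]-3,4-dihydro-2H-chromen-4-yl}-3,4-dihydro-2H-chromen-3-ol
Product: 16 (2R,3S)-2-(3,4-dihydroxyphenyl)-8-[(2S,4R)-2-(3,4-dihydroxyphenyl)-7-hydroxy-3,4-dihydro-2H-chromen-4-yl]-3,4-dihydro-2H-chromene-3,5,7-triol
Conditions: H2 (1 atm), Pd(OH)2/C (20 wt %), THF/MeOH/H2O (20:20:1), 25 °C
Reagents that add atoms: none
Why: Hydrogenolysis of the seven benzyl ethers should leave the ring C–O bonds and the doubly benzylic C4–C8 bond intact under these mild conditions, as in standard proanthocyanidin deprotections, and touches no stereocentre.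

**Compound list**

1 | 1-[3,4-bis(benzyloxy)phenyl]ethan-1-one | CC(=O)c1ccc(OCc2ccccc2)c(OCc2ccccc2)c1 | starting material
2 | 2-(bromomethyl)-1,3,5-trifluorobenzene (2,4,6-trifluorobenzyl bromide) | BrCc1c(F)cc(F)cc1F | starting material
3 | 1-[3,4-bis(benzyloxy)phenyl]-3-(2,4,6-trifluorophenyl)propan-1-one | O=C(CCc1c(F)cc(F)cc1F)c1ccc(OCc2ccccc2)c(OCc2ccccc2)c1 | intermediate (not isolated)
4 | 2-[3,4-bis(benzyloxy)phenyl]-5,7-difluoro-4H-chromene | Fc1cc(F)c2c(c1)OC(=CC2)c1ccc(OCc3ccccc3)c(OCc3ccccc3)c1 | intermediate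
5 | [(2,3-trans)-2-[3,4-bis(benzyloxy)phenyl]-5,7-difluorochroman-3-yl](isopinocampheyl)borane, boron on C3 on the face later taken by the hydroxyl of 6, terpene group from (+)-α-pinene, drawn as monomer | C[C@H]1[C@H](B[C@H]3Cc4c(F)cc(F)cc4O[C@@H]3c3ccc(OCc4ccccc4)c(OCc4ccccc4)c3)C[C@@H]2C[C@H]1C2(C)C | intermediate (not isolated)
6 | (2R,3S)-2-[3,4-bis(benzyloxy)phenyl]-5,7-difluoro-3,4-dihydro-2H-chromen-3-ol | O[C@H]1Cc2c(F)cc(F)cc2O[C@@H]1c1ccc(OCc2ccccc2)c(OCc2ccccc2)c1 | intermediate
7 | (2R,3S)-7-(benzyloxy)-2-[3,4-bis(benzyloxy)phenyl]-5-fluoro-3,4-dihydro-2H-chromen-3-ol | O[C@H]1Cc2c(F)cc(OCc3ccccc3)cc2O[C@@H]1c1ccc(OCc2ccccc2)c(OCc2ccccc2)c1 | intermediate (not isolated)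
8 | (2R,3S)-5-(benzyloxy)-2-[3,4-bis(benzyloxy)phenyl]-7-fluoro-3,4-dihydro-2H-chromen-3-ol | O[C@H]1Cc2c(OCc3ccccc3)cc(F)cc2O[C@@H]1c1ccc(OCc2ccccc2)c(OCc2ccccc2)c1 | intermediate (not isolated)
9 | (2R,3S)-5,7-bis(benzyloxy)-2-[3,4-bis(benzyloxy)phenyl]-3,4-dihydro-2H-chromen-3-ol (5,7,3',4'-tetra-O-benzyl-(+)-catechin) | O[C@H]1Cc2c(OCc3ccccc3)cc(OCc3ccccc3)cc2O[C@@H]1c1ccc(OCc2ccccc2)c(OCc2ccccc2)c1 | intermediate
10 | 7-hydroxy-4H-chromen-4-one | O=c1ccoc2cc(O)ccc12 | starting material
11 | 7-(benzyloxy)-4H-chromen-4-one | O=c1ccoc2cc(OCc3ccccc3)ccc12 | intermediate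
12 | [3,4-bis(benzyloxy)phenyl]boronic acid | OB(O)c1ccc(OCc2ccccc2)c(OCc2ccccc2)c1 | starting material
13 | (2S)-7-(benzyloxy)-2-[3,4-bis(benzyloxy)phenyl]-2,3-dihydro-4H-chromen-4-one | c1ccccc1COc1ccc2c(c1)O[C@H](c1ccc(OCc3ccccc3)c(OCc3ccccc3)c1)CC2=O | intermediate
14 | (2S,4S)-7-(benzyloxy)-2-[3,4-bis(benzyloxy)phenyl]-3,4-dihydro-2H-chromen-4-ol (2,4-cis) | c1ccccc1COc1ccc2c(c1)O[C@H](c1ccc(OCc3ccccc3)c(OCc3ccccc3)c1)C[C@@H]2O | intermediate
15 | (2R,3S)-5,7-bis(benzyloxy)-2-[3,4-bis(benzyloxy)phenyl]-8-{(2S,4R)-7-(benzyloxy)-2-[3,4-bis(benzyloxy)phenyl]-3,4-dihydro-2H-chromen-4-yl}-3,4-dihydro-2H-chromen-3-ol | c1ccccc1COc1ccc2c(c1)O[C@H](c1ccc(OCc3ccccc3)c(OCc3ccccc3)c1)C[C@H]2c1c(OCc3ccccc3)cc(OCc3ccccc3)c2c1O[C@H](c1ccc(OCc3ccccc3)c(OCc3ccccc3)c1)[C@@H](O)C2 | intermediate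
16 | (2R,3S)-2-(3,4-dihydroxyphenyl)-8-[(2S,4R)-2-(3,4-dihydroxyphenyl)-7-hydroxy-3,4-dihydro-2H-chromen-4-yl]-3,4-dihydro-2H-chromene-3,5,7-triol | Oc1ccc2c(c1)O[C@H](c1ccc(O)c(O)c1)C[C@H]2c1c(O)cc(O)c2c1O[C@H](c1ccc(O)c(O)c1)[C@@H](O)C2 | target

**Step count and risks**

Total steps: 8. Longest linear sequence: 5 steps (1 → 2 → 3 → 7 → 8; the upper-unit branch 4 → 5 → 6 → 7 → 8 is equally long).

Most likely to fail, first: step 7. The cation from 14 may be attacked to a large extent on the face cis to the 2-aryl group (poor facial selectivity at C4). It may also be attacked through C6 of 9, or lose a proton to the flav-3-ene. The fallback sets out from 10 and 12 (with 9) and comes back to the route at 16. Compound 10 is used without benzylation, and conjugate addition of 12 under the conditions of step 5 should give (2S)-2-[3,4-bis(benzyloxy)phenyl]-7-hydroxy-2,3-dihydro-4H-chromen-4-one F1. NaBH4 then gives (2S,4S)-2-[3,4-bis(benzyloxy)phenyl]-3,4-dihydro-2H-chromene-4,7-diol F2. With a BINOL-derived chiral phosphoric acid (3,3'-bis(2,4,6-triisopropylphenyl) type, 10 mol %, CH2Cl2, 4 Å molecular sieves, −40 °C), F2 should lose water to the para-quinone methide (2S)-2-[3,4-bis(benzyloxy)phenyl]-2,3-dihydro-7H-chromen-7-one F3 (not isolated). C8 of 9 then adds in a 1,6-addition inside the hydrogen-bonded ion pair, so the face of C4 is chosen by the catalyst antipode and no longer by the substrate. The product is the hexabenzyl ether (2R,3S)-5,7-bis(benzyloxy)-2-[3,4-bis(benzyloxy)phenyl]-8-{(2S,4R)-2-[3,4-bis(benzyloxy)phenyl]-7-hydroxy-3,4-dihydro-2H-chromen-4-yl}-3,4-dihydro-2H-chromen-3-ol F4, and hydrogenolysis as in step 8 gives 16.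

Second: step 2. The isopinocampheyl reagent may discriminate the two faces of the hindered trisubstituted enol ether insufficiently, so that the alcohol is formed with low enantiomeric purity. The fallback sets out from 4 and comes back at 6, and replaces reagent control by resolution. Hydroboration of 4 with BH3·SMe2 (THF, 0 °C) and NaOH/H2O2 should give the racemic trans alcohol, that is 6 together with its enantiomer (2S,3R)-2-[3,4-bis(benzyloxy)phenyl]-5,7-difluoro-3,4-dihydro-2H-chromen-3-ol F5. Esterification with (S)-2-methoxy-2-phenylacetic acid (DCC, DMAP, CH2Cl2) gives the diastereomeric esters, the (S)-O-methylmandelate of 6 F6 and the (S)-O-methylmandelate of F5 F7, which are separated by chromatography or crystallisation. LiOH (THF/H2O) cleaves F6 back to 6.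

Third: step 3. The second fluoride may resist displacement once ring A carries two oxygen substituents, or the material may degrade at the temperature needed. The fallback sets out from 1 and comes back at 9; it installs both benzyloxy groups before the annulation and closes O1–C8a by copper catalysis, not SNAr. Purchased 1,3-bis(benzyloxy)-5-bromobenzene is formylated ortho to bromine (POCl3, DMF, Vilsmeier–Haack) to 2,4-bis(benzyloxy)-6-bromobenzaldehyde F8. This is reduced (NaBH4) to [2,4-bis(benzyloxy)-6-bromophenyl]methanol F9 and converted (PBr3) into 1,5-bis(benzyloxy)-3-bromo-2-(bromomethyl)benzene F10. The potassium enolate of 1 is alkylated with F10 to 3-[2,4-bis(benzyloxy)-6-bromophenyl]-1-[3,4-bis(benzyloxy)phenyl]propan-1-one F11. Intramolecular enolate O-arylation (CuI 10 mol %, 1,10-phenanthroline, K3PO4, DMF, 110 °C) gives 5,7-bis(benzyloxy)-2-[3,4-bis(benzyloxy)phenyl]-4H-chromene F12. Hydroboration–oxidation as in step 2, through the flavanyl(isopinocampheyl)borane F13 (not isolated), gives 9.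

**Further compounds**

F1 | step 7 | (2S)-2-[3,4-bis(benzyloxy)phenyl]-7-hydroxy-2,3-dihydro-4H-chromen-4-one | Oc1ccc2c(c1)O[C@H](c1ccc(OCc3ccccc3)c(OCc3ccccc3)c1)CC2=O
F2 | step 7 | (2S,4S)-2-[3,4-bis(benzyloxy)phenyl]-3,4-dihydro-2H-chromene-4,7-diol | Oc1ccc2c(c1)O[C@H](c1ccc(OCc3ccccc3)c(OCc3ccccc3)c1)C[C@@H]2O
F3 | step 7 | (2S)-2-[3,4-bis(benzyloxy)phenyl]-2,3-dihydro-7H-chromen-7-one (para-quinone methide) | O=C1C=CC2=CC[C@@H](c3ccc(OCc4ccccc4)c(OCc4ccccc4)c3)OC2=C1
F4 | step 7 | (2R,3S)-5,7-bis(benzyloxy)-2-[3,4-bis(benzyloxy)phenyl]-8-{(2S,4R)-2-[3,4-bis(benzyloxy)phenyl]-7-hydroxy-3,4-dihydro-2H-chromen-4-yl}-3,4-dihydro-2H-chromen-3-ol | Oc1ccc2c(c1)O[C@H](c1ccc(OCc3ccccc3)c(OCc3ccccc3)c1)C[C@H]2c1c(OCc3ccccc3)cc(OCc3ccccc3)c2c1O[C@H](c1ccc(OCc3ccccc3)c(OCc3ccccc3)c1)[C@@H](O)C2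
F5 | step 2 | (2S,3R)-2-[3,4-bis(benzyloxy)phenyl]-5,7-difluoro-3,4-dihydro-2H-chromen-3-ol | O[C@@H]1Cc2c(F)cc(F)cc2O[C@H]1c1ccc(OCc2ccccc2)c(OCc2ccccc2)c1
F6 | step 2 | (2R,3S)-2-[3,4-bis(benzyloxy)phenyl]-5,7-difluoro-3,4-dihydro-2H-chromen-3-yl (S)-2-methoxy-2-phenylacetate | CO[C@@H](c1ccccc1)C(=O)O[C@H]1Cc2c(F)cc(F)cc2O[C@@H]1c1ccc(OCc2ccccc2)c(OCc2ccccc2)c1
F7 | step 2 | (2S,3R)-2-[3,4-bis(benzyloxy)phenyl]-5,7-difluoro-3,4-dihydro-2H-chromen-3-yl (S)-2-methoxy-2-phenylacetate | CO[C@@H](c1ccccc1)C(=O)O[C@@H]1Cc2c(F)cc(F)cc2O[C@H]1c1ccc(OCc2ccccc2)c(OCc2ccccc2)c1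
F8 | step 3 | 2,4-bis(benzyloxy)-6-bromobenzaldehyde | O=Cc1c(Br)cc(OCc2ccccc2)cc1OCc1ccccc1
F9 | step 3 | [2,4-bis(benzyloxy)-6-bromophenyl]methanol | OCc1c(Br)cc(OCc2ccccc2)cc1OCc1ccccc1
F10 | step 3 | 1,5-bis(benzyloxy)-3-bromo-2-(bromomethyl)benzene | BrCc1c(Br)cc(OCc2ccccc2)cc1OCc1ccccc1
F11 | step 3 | 3-[2,4-bis(benzyloxy)-6-bromophenyl]-1-[3,4-bis(benzyloxy)phenyl]propan-1-one | O=C(CCc1c(Br)cc(OCc2ccccc2)cc1OCc1ccccc1)c1ccc(OCc2ccccc2)c(OCc2ccccc2)c1
F12 | step 3 | 5,7-bis(benzyloxy)-2-[3,4-bis(benzyloxy)phenyl]-4H-chromene | c1ccccc1COc1cc(OCc3ccccc3)c2c(c1)OC(=CC2)c1ccc(OCc3ccccc3)c(OCc3ccccc3)c1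
F13 | step 3 | [(2,3-trans)-5,7-bis(benzyloxy)-2-[3,4-bis(benzyloxy)phenyl]chroman-3-yl](isopinocampheyl)borane, configured at C2 and C3 as 9 | C[C@H]1[C@H](B[C@H]3Cc4c(OCc5ccccc5)cc(OCc5ccccc5)cc4O[C@@H]3c3ccc(OCc4ccccc4)c(OCc4ccccc4)c3)C[C@@H]2C[C@H]1C2(C)C
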